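**Strategy.** The flavanone is cut at the aryl ether bond O1–C8a. Because O1 joins the benzylic stereocentre C2 to C8a of ring A, ring C can be closed at that aryl C–O bond by a palladium-catalysed intramolecular etherification in which the preformed (S)-carbinol oxygen replaces an ortho bromide; one operation builds ring C and leaves C2 untouched. The cyclisation substrate is a (1S)-1-aryl-3-(2-bromo-4,6-disilyloxyphenyl)propane-1,3-diol whose C3 oxygen (the later C4) is capped as a triethylsilyl ether, so that only the C1 hydroxyl can bind palladium. It is assembled by an aldol union of a ring B methyl ketone with a ring A aldehyde and a CBS reduction.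

Key step: step 11

Remark: the chain carbon that becomes C4 is formed racemic in step 9 and is carried as both epimers (drawn without configuration), because it ends as the C4 ketone in step 13.
Remark: the C4 oxygen is silylated before ring closure because a free benzylic alkoxide next to the C–Br bond could chelate palladium in a five-membered ring, be oxidised to the ketone and reduce the aryl bromide.
Remark: LDA is taken as a commercial solution; phenols are protected as TBS (ring A) and TIPS (ring B) ethers, the two alkyl oxygens as TES ethers.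

**Step 1**
Reactants: 1 geranyl acetate
Product: 3 (E)-7-hydroxy-3,7-dimethyloct-2-en-1-yl acetate, via alkylmercury acetate 2 (not isolated)
Conditions: Hg(OAc)2, THF/H2O, rt; then NaOH aq, NaBH4, 0 °C
Reagents that add atoms: water, O
Why: Markovnikov oxymercuration–demercuration should hydrate only the distal 6,7-alkene, because the 2,3-alkene is deactivated by the allylic acetoxy group, and no stereocentre remains after demercuration.

**Step 2**
Reactants: 3 (E)-7-hydroxy-3,7-dimethyloct-2-en-1-yl acetate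
Product: 4 (E)-3,7-dimethyl-7-(triethylsilyloxy)oct-2-en-1-yl acetate
Conditions: TESOTf, 2,6-lutidine, CH2Cl2, –78 → 0 °C
Reagents that add atoms: triethylsilyl triflate, CC[Si](CC)(CC)OS(=O)(=O)C(F)(F)F
Why: Silylation of a tertiary alcohol with a silyl triflate and a hindered pyridine base is standard and leaves the allylic acetate untouched.

**Step 3**
Reactants: 5 4'-hydroxyacetophenone
Product: 6 3'-bromo-4'-hydroxyacetophenone
Conditions: NBS (1.0 equiv), MeCN, 0 °C → rt
Reagents that add atoms: N-bromosuccinimide, O=C1CCC(=O)N1Br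
Why: Electrophilic aromatic bromination should go ortho to the phenol, since the para position is blocked and the acetyl group directs to the same carbon, with one equivalent of NBS limiting dibromination.

**Step 4**
Reactants: 6 3'-bromo-4'-hydroxyacetophenone
Product: 7 3'-bromo-4'-(triisopropylsilyloxy)acetophenone
Conditions: TIPSCl, imidazole, DMF, rt
Reagents that add atoms: triisopropylsilyl chloride, CC(C)[Si](Cl)(C(C)C)C(C)C
Why: Phenol silylation under imidazole catalysis is routine, and the triisopropylsilyl ether is chosen because it should survive the aqueous carbonate of step 6.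

**Step 5**
Reactants: 7 3'-bromo-4'-(triisopropylsilyloxy)acetophenone
Product: 8 3'-(4,4,5,5-tetramethyl-1,3,2-dioxaborolan-2-yl)-4'-(triisopropylsilyloxy)acetophenone
Conditions: B2pin2, PdCl2(dppf) (cat.), KOAc, dioxane, 90 °C
Reagents that add atoms: bis(pinacolato)diboron, CC1(C)OB(OC1(C)C)B1OC(C)(C)C(C)(C)O1
Why: Miyaura borylation of an aryl bromide tolerates the methyl ketone and the silyl ether, and the weak acetate base avoids enolate chemistry.

**Step 6**
Reactants: 8 3'-(4,4,5,5-tetramethyl-1,3,2-dioxaborolan-2-yl)-4'-(triisopropylsilyloxy)acetophenone; 4 (E)-3,7-dimethyl-7-(triethylsilyloxy)oct-2-en-1-yl acetate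
Product: 9 3'-[(E)-3,7-dimethyl-7-(triethylsilyloxy)oct-2-en-1-yl]-4'-(triisopropylsilyloxy)acetophenone
Conditions: Pd(PPh3)4 (cat.), K2CO3, THF/H2O, 65 °C
Reagents that add atoms: none
Why: In this Suzuki–Miyaura allyl–aryl coupling zerovalent palladium ionises the allylic acetate to a π-allyl complex, the arylboronate transmetalates and reductive elimination at the unsubstituted allyl terminus should give the linear product, the E geometry being kept because syn–anti exchange at the disubstituted terminus is slow.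

**Step 7**
Reactants: 10 5-bromoresorcinol
Product: 12 2-bromo-4,6-dihydroxybenzaldehyde, via aryl iminium chloride 11 (not isolated)
Conditions: POCl3, DMF, MeCN, 0 °C → rt; then H2O, 50 °C
Reagents that add atoms: N,N-dimethylformamide, CN(C)C=O; water, O
Why: Vilsmeier–Haack formylation of a resorcinol should occur mainly at the carbon para to one hydroxyl and ortho to the other (here the one next to bromine), as with resorcinol and orcinol, and the minor isomer formylated between the hydroxyls is removed by crystallisation or chromatography.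

**Step 8**
Reactants: 12 2-bromo-4,6-dihydroxybenzaldehyde
Product: 13 2-bromo-4,6-bis(tert-butyldimethylsilyloxy)benzaldehyde
Conditions: TBSCl, imidazole, DMF, rt
Reagents that add atoms: tert-butyldimethylsilyl chloride, CC(C)(C)[Si](C)(C)Cl
Why: Double phenol silylation with excess silyl chloride and imidazole is standard, the hydrogen-bonded ortho hydroxyl reacting more slowly but completely.

**Step 9**
Reactants: 9 3'-[(E)-3,7-dimethyl-7-(triethylsilyloxy)oct-2-en-1-yl]-4'-(triisopropylsilyloxy)acetophenone; 13 2-bromo-4,6-bis(tert-butyldimethylsilyloxy)benzaldehyde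
Product: 16 3-[2-bromo-4,6-bis(tert-butyldimethylsilyloxy)phenyl]-1-{3-[(E)-3,7-dimethyl-7-(triethylsilyloxy)oct-2-en-1-yl]-4-(triisopropylsilyloxy)phenyl}-3-(triethylsilyloxy)propan-1-one (racemic at C3), via lithium enolate 14 (not isolated), via lithium aldolate 15 (not isolated)
Conditions: LDA, THF, –78 °C; 13, –78 °C; then TESOTf, –78 → –40 °C
Reagents that add atoms: triethylsilyl triflate, CC[Si](CC)(CC)OS(=O)(=O)C(F)(F)F
Why: Directed aldol addition of the kinetic lithium enolate of a methyl ketone to a non-enolisable aldehyde is reliable at –78 °C, and O-silylation of the aldolate in the same flask should block retro-aldol cleavage and silyl transfer from the ortho aryl silyl ether, the new carbinol centre being formed without control.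

**Step 10**
Reactants: 16 3-[2-bromo-4,6-bis(tert-butyldimethylsilyloxy)phenyl]-1-{3-[(E)-3,7-dimethyl-7-(triethylsilyloxy)oct-2-en-1-yl]-4-(triisopropylsilyloxy)phenyl}-3-(triethylsilyloxy)propan-1-one
Product: 17 (1S)-3-[2-bromo-4,6-bis(tert-butyldimethylsilyloxy)phenyl]-1-{3-[(E)-3,7-dimethyl-7-(triethylsilyloxy)oct-2-en-1-yl]-4-(triisopropylsilyloxy)phenyl}-3-(triethylsilyloxy)propan-1-ol (both C3 epimers)
Conditions: (R)-2-methyl-CBS-oxazaborolidine (cat.), catecholborane, toluene, –78 → –40 °C
Reagents that add atoms: none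
Why: In this Corey–Bakshi–Shibata reduction the (R)-oxazaborolidine should place the aryl group as the large substituent and deliver hydride to the Re face, setting the (S)-carbinol under catalyst control for both C3 epimers, while catecholborane does not hydroborate the trisubstituted alkene.

**Step 11**
Reactants: 17 (1S)-3-[2-bromo-4,6-bis(tert-butyldimethylsilyloxy)phenyl]-1-{3-[(E)-3,7-dimethyl-7-(triethylsilyloxy)oct-2-en-1-yl]-4-(triisopropylsilyloxy)phenyl}-3-(triethylsilyloxy)propan-1-ol
Product: 18 (2S)-5,7-bis(tert-butyldimethylsilyloxy)-2-{3-[(E)-3,7-dimethyl-7-(triethylsilyloxy)oct-2-en-1-yl]-4-(triisopropylsilyloxy)phenyl}-4-(triethylsilyloxy)chroman (both C4 epimers)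
Conditions: Pd2(dba)3 (cat.), 2-(di-tert-butylphosphino)-1,1'-binaphthyl, Cs2CO3, toluene, 80 °C
Reagents that add atoms: none
Why: Zerovalent palladium carrying the bulky di-tert-butyl biaryl phosphine should insert into the C8a–Br bond of ring A, Cs2CO3 should then bring the C2 hydroxyl onto palladium as an alkoxide, and C–O reductive elimination should forge O1–C8a. The closest known reaction type is the intramolecular Buchwald–Hartwig etherification of secondary alcohols with aryl bromides that gives chromans. Ring C closes in a 6-exo mode, the tethered oxygen attacking the metal-bound aryl carbon through a seven-membered palladacycle that contracts on reductive elimination. No stereocentre is created: C2 keeps its S configuration because its C–O bond is never broken, and the C4 epimers are carried on together. The step needs reductive elimination to outrun beta-hydride loss from the alkoxide, which the bulky electron-rich ligand and the position of both silyloxy groups meta to the bromide favour. It also needs only the C2 oxygen to reach palladium, which the triethylsilyl cap on the C4 oxygen secures by shutting off the five-membered oxapalladacycle that would otherwise oxidise C4 and reduce the aryl bromide.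

**Step 12**
Reactants: 18 (2S)-5,7-bis(tert-butyldimethylsilyloxy)-2-{3-[(E)-3,7-dimethyl-7-(triethylsilyloxy)oct-2-en-1-yl]-4-(triisopropylsilyloxy)phenyl}-4-(triethylsilyloxy)chroman
Product: 19 (2S)-5,7-bis(tert-butyldimethylsilyloxy)-2-{3-[(E)-7-hydroxy-3,7-dimethyloct-2-en-1-yl]-4-(triisopropylsilyloxy)phenyl}chroman-4-ol (both C4 epimers)
Conditions: AcOH/THF/H2O (3:1:1), rt
Reagents that add atoms: none
Why: Acid-catalysed hydrolysis should remove both triethylsilyl ethers, which are far more acid-labile than the phenolic TBS and TIPS ethers, while acetic acid is too weak to ionise the electron-rich C4 benzylic position.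

**Step 13**
Reactants: 19 (2S)-5,7-bis(tert-butyldimethylsilyloxy)-2-{3-[(E)-7-hydroxy-3,7-dimethyloct-2-en-1-yl]-4-(triisopropylsilyloxy)phenyl}chroman-4-ol
Product: 20 (2S)-5,7-bis(tert-butyldimethylsilyloxy)-2-{3-[(E)-7-hydroxy-3,7-dimethyloct-2-en-1-yl]-4-(triisopropylsilyloxy)phenyl}chroman-4-one
Conditions: Dess–Martin periodinane, CH2Cl2, 0 °C → rt
Reagents that add atoms: none
Why: Dess–Martin oxidation converts the secondary benzylic alcohol of both epimers into the single C4 ketone under near-neutral conditions that leave the tertiary alcohol, the alkene, the aryl silyl ethers and C2 alone.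

**Step 14**
Reactants: 20 (2S)-5,7-bis(tert-butyldimethylsilyloxy)-2-{3-[(E)-7-hydroxy-3,7-dimethyloct-2-en-1-yl]-4-(triisopropylsilyloxy)phenyl}chroman-4-one
Product: 21 (2S)-5,7-dihydroxy-2-{4-hydroxy-3-[(E)-7-hydroxy-3,7-dimethyloct-2-en-1-yl]phenyl}chroman-4-one (CNP0161524.1)
Conditions: TBAF, AcOH (premixed 1:1), THF, 0 °C → rt
Reagents that add atoms: none
Why: Fluoride-mediated cleavage of the three aryl silyl ethers under acetic acid buffering keeps the phenols protonated, so the base-triggered ring opening to the chalcone that would racemise C2 should not occur.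

**Compound list**
1 | geranyl acetate | CC(C)=CCC/C(C)=C/COC(C)=O | starting material
2 | (E)-6-(acetoxymercurio)-7-hydroxy-3,7-dimethyloct-2-en-1-yl acetate (racemic) | C/C(=C\COC(C)=O)CCC([Hg]OC(C)=O)C(C)(C)O | intermediate (not isolated)
3 | (E)-7-hydroxy-3,7-dimethyloct-2-en-1-yl acetate | C/C(=C\COC(C)=O)CCCC(C)(C)O | intermediate
4 | (E)-3,7-dimethyl-7-(triethylsilyloxy)oct-2-en-1-yl acetate | C/C(=C\COC(C)=O)CCCC(C)(C)O[Si](CC)(CC)CC | intermediate
5 | 4'-hydroxyacetophenone | CC(=O)c1ccc(O)cc1 | starting material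
6 | 3'-bromo-4'-hydroxyacetophenone | CC(=O)c1ccc(O)c(Br)c1 | intermediate
7 | 3'-bromo-4'-(triisopropylsilyloxy)acetophenone | CC(=O)c1ccc(O[Si](C(C)C)(C(C)C)C(C)C)c(Br)c1 | intermediate
8 | 3'-(4,4,5,5-tetramethyl-1,3,2-dioxaborolan-2-yl)-4'-(triisopropylsilyloxy)acetophenone | CC(=O)c1ccc(O[Si](C(C)C)(C(C)C)C(C)C)c(B2OC(C)(C)C(C)(C)O2)c1 | intermediate
9 | 3'-[(E)-3,7-dimethyl-7-(triethylsilyloxy)oct-2-en-1-yl]-4'-(triisopropylsilyloxy)acetophenone | C/C(=C\Cc1cc(C(C)=O)ccc1O[Si](C(C)C)(C(C)C)C(C)C)CCCC(C)(C)O[Si](CC)(CC)CC | intermediate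
10 | 5-bromoresorcinol | Oc1cc(O)cc(Br)c1 | starting material
11 | (2-bromo-4,6-dihydroxybenzylidene)dimethylammonium chloride | C[N+](C)=Cc1c(O)cc(O)cc1Br.[Cl-] | intermediate (not isolated)
12 | 2-bromo-4,6-dihydroxybenzaldehyde | O=Cc1c(O)cc(O)cc1Br | intermediate
13 | 2-bromo-4,6-bis(tert-butyldimethylsilyloxy)benzaldehyde | O=Cc1c(O[Si](C)(C)C(C)(C)C)cc(O[Si](C)(C)C(C)(C)C)cc1Br | intermediate
14 | lithium enolate of ketone 9 | C/C(=C\Cc1cc(C(=C)O[Li])ccc1O[Si](C(C)C)(C(C)C)C(C)C)CCCC(C)(C)O[Si](CC)(CC)CC | intermediate (not isolated)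
15 | lithium aldolate from 14 and 13 (racemic) | C/C(=C\Cc1cc(C(=O)CC(O[Li])c2c(O[Si](C)(C)C(C)(C)C)cc(O[Si](C)(C)C(C)(C)C)cc2Br)ccc1O[Si](C(C)C)(C(C)C)C(C)C)CCCC(C)(C)O[Si](CC)(CC)CC | intermediate (not isolated)
16 | 3-[2-bromo-4,6-bis(tert-butyldimethylsilyloxy)phenyl]-1-{3-[(E)-3,7-dimethyl-7-(triethylsilyloxy)oct-2-en-1-yl]-4-(triisopropylsilyloxy)phenyl}-3-(triethylsilyloxy)propan-1-one (racemic at C3) | C/C(=C\Cc1cc(C(=O)CC(O[Si](CC)(CC)CC)c2c(O[Si](C)(C)C(C)(C)C)cc(O[Si](C)(C)C(C)(C)C)cc2Br)ccc1O[Si](C(C)C)(C(C)C)C(C)C)CCCC(C)(C)O[Si](CC)(CC)CC | intermediate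
17 | (1S)-3-[2-bromo-4,6-bis(tert-butyldimethylsilyloxy)phenyl]-1-{3-[(E)-3,7-dimethyl-7-(triethylsilyloxy)oct-2-en-1-yl]-4-(triisopropylsilyloxy)phenyl}-3-(triethylsilyloxy)propan-1-ol (both C3 epimers) | C/C(=C\Cc1cc([C@@H](O)CC(O[Si](CC)(CC)CC)c2c(O[Si](C)(C)C(C)(C)C)cc(O[Si](C)(C)C(C)(C)C)cc2Br)ccc1O[Si](C(C)C)(C(C)C)C(C)C)CCCC(C)(C)O[Si](CC)(CC)CC | intermediate
18 | (2S)-5,7-bis(tert-butyldimethylsilyloxy)-2-{3-[(E)-3,7-dimethyl-7-(triethylsilyloxy)oct-2-en-1-yl]-4-(triisopropylsilyloxy)phenyl}-4-(triethylsilyloxy)chroman (both C4 epimers) | C/C(=C\Cc1cc([C@@H]2CC(O[Si](CC)(CC)CC)c3c(O[Si](C)(C)C(C)(C)C)cc(O[Si](C)(C)C(C)(C)C)cc3O2)ccc1O[Si](C(C)C)(C(C)C)C(C)C)CCCC(C)(C)O[Si](CC)(CC)CC | intermediate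
19 | (2S)-5,7-bis(tert-butyldimethylsilyloxy)-2-{3-[(E)-7-hydroxy-3,7-dimethyloct-2-en-1-yl]-4-(triisopropylsilyloxy)phenyl}chroman-4-ol (both C4 epimers) | C/C(=C\Cc1cc([C@@H]2CC(O)c3c(O[Si](C)(C)C(C)(C)C)cc(O[Si](C)(C)C(C)(C)C)cc3O2)ccc1O[Si](C(C)C)(C(C)C)C(C)C)CCCC(C)(C)O | intermediate
20 | (2S)-5,7-bis(tert-butyldimethylsilyloxy)-2-{3-[(E)-7-hydroxy-3,7-dimethyloct-2-en-1-yl]-4-(triisopropylsilyloxy)phenyl}chroman-4-one | C/C(=C\Cc1cc([C@@H]2CC(=O)c3c(O[Si](C)(C)C(C)(C)C)cc(O[Si](C)(C)C(C)(C)C)cc3O2)ccc1O[Si](C(C)C)(C(C)C)C(C)C)CCCC(C)(C)O | intermediate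
21 | (2S)-5,7-dihydroxy-2-{4-hydroxy-3-[(E)-7-hydroxy-3,7-dimethyloct-2-en-1-yl]phenyl}chroman-4-one (CNP0161524.1) | C/C(=C\Cc1cc([C@@H]2CC(=O)c3c(O)cc(O)cc3O2)ccc1O)CCCC(C)(C)O | target

**Step count.** Total: 14 steps. Longest linear sequence: 10 steps (from 5 through steps 3, 4, 5, 6, 9, 10, 11, 12, 13 and 14).

**Steps most likely to fail**

Step 11. After oxidative addition the palladium alkoxide may lose the C2 hydride faster than it reductively eliminates, which would give back an aryl ketone and a debrominated ring A. The triethylsilyl group may also wander between the two chain oxygens under carbonate. Fallback, setting out from 16 and returning at 18: ring C would be closed at the other ether bond, O1–C2, by a Mitsunobu displacement with inversion. Ketone 16 would be reduced with the enantiomeric (S)-2-methyl-CBS-oxazaborolidine and catecholborane to the (1R)-alcohol F1. Miyaura borylation of its aryl bromide (B2pin2, PdCl2(dppf), KOAc, dioxane) would give the arylboronate F2, and buffered oxidation (H2O2, pH 7 phosphate, THF) would give the phenol F3. PPh3 and DIAD in THF at 0 °C would then let the phenol oxygen displace the activated benzylic hydroxyl with inversion, giving the (2S)-chroman 18.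

Step 6. The π-allyl intermediate may lose its E geometry or couple at the substituted terminus, it may shed a hydride to give a triene, and the hindered ortho-silyloxy arylboronate may protodeboronate before it transmetalates. Fallback, setting out from 7 and 4 and returning at 9: a nickel-catalysed reductive cross-electrophile coupling of aryl bromide 7 with allylic acetate 4 (NiCl2(dme), 4,4'-di-tert-butyl-2,2'-bipyridine, zinc powder, DMA, rt to 40 °C) would form the same aryl–allyl bond without any organoboron partner, and step 5 would be dropped.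

Step 9. The lithium aldolate of an electron-rich, doubly ortho-substituted benzaldehyde may revert by retro-aldol cleavage, or take a silyl group from the neighbouring aryl ether, before the triflate caps it. Fallback, setting out from 9 and returning at 16: a Mukaiyama aldol that never forms a basic aldolate. Ketone 9 would be converted (LDA, TMSCl, THF, –78 °C) into the trimethylsilyl enol ether F4, which would be added to aldehyde 13 with BF3·OEt2 in CH2Cl2 at –78 °C to give, after aqueous work-up, the β-hydroxy ketone F5. Silylation of F5 with TESOTf and 2,6-lutidine at –78 °C would give 16.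

**Further compounds**
F1 | step 11 | (1R)-3-[2-bromo-4,6-bis(tert-butyldimethylsilyloxy)phenyl]-1-{3-[(E)-3,7-dimethyl-7-(triethylsilyloxy)oct-2-en-1-yl]-4-(triisopropylsilyloxy)phenyl}-3-(triethylsilyloxy)propan-1-ol (both C3 epimers) | C/C(=C\Cc1cc([C@H](O)CC(O[Si](CC)(CC)CC)c2c(O[Si](C)(C)C(C)(C)C)cc(O[Si](C)(C)C(C)(C)C)cc2Br)ccc1O[Si](C(C)C)(C(C)C)C(C)C)CCCC(C)(C)O[Si](CC)(CC)CC
F2 | step 11 | (1R)-3-[2-(4,4,5,5-tetramethyl-1,3,2-dioxaborolan-2-yl)-4,6-bis(tert-butyldimethylsilyloxy)phenyl]-1-{3-[(E)-3,7-dimethyl-7-(triethylsilyloxy)oct-2-en-1-yl]-4-(triisopropylsilyloxy)phenyl}-3-(triethylsilyloxy)propan-1-ol | C/C(=C\Cc1cc([C@H](O)CC(O[Si](CC)(CC)CC)c2c(O[Si](C)(C)C(C)(C)C)cc(O[Si](C)(C)C(C)(C)C)cc2B3OC(C)(C)C(C)(C)O3)ccc1O[Si](C(C)C)(C(C)C)C(C)C)CCCC(C)(C)O[Si](CC)(CC)CC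
F3 | step 11 | (1R)-3-[2-hydroxy-4,6-bis(tert-butyldimethylsilyloxy)phenyl]-1-{3-[(E)-3,7-dimethyl-7-(triethylsilyloxy)oct-2-en-1-yl]-4-(triisopropylsilyloxy)phenyl}-3-(triethylsilyloxy)propan-1-ol | C/C(=C\Cc1cc([C@H](O)CC(O[Si](CC)(CC)CC)c2c(O[Si](C)(C)C(C)(C)C)cc(O[Si](C)(C)C(C)(C)C)cc2O)ccc1O[Si](C(C)C)(C(C)C)C(C)C)CCCC(C)(C)O[Si](CC)(CC)CC
F0 | step 6 | none | none
F4 | step 9 | trimethylsilyl enol ether of ketone 9 | C/C(=C\Cc1cc(C(=C)O[Si](C)(C)C)ccc1O[Si](C(C)C)(C(C)C)C(C)C)CCCC(C)(C)O[Si](CC)(CC)CC
F5 | step 9 | 3-[2-bromo-4,6-bis(tert-butyldimethylsilyloxy)phenyl]-1-{3-[(E)-3,7-dimethyl-7-(triethylsilyloxy)oct-2-en-1-yl]-4-(triisopropylsilyloxy)phenyl}-3-hydroxypropan-1-one (racemic) | C/C(=C\Cc1cc(C(=O)CC(O)c2c(O[Si](C)(C)C(C)(C)C)cc(O[Si](C)(C)C(C)(C)C)cc2Br)ccc1O[Si](C(C)C)(C(C)C)C(C)C)CCCC(C)(C)O[Si](CC)(CC)CC
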